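## Structural features

Compound 26 is an achiral chain of four benzene rings (A–D) joined only by three diaryl ether oxygens. It carries eleven free hydroxyls and no stereocentre, so no relations between neighbouring stereocentres arise. Ring A is a benzene-1,3,5-triol bound through the oxygen at C2. Ring B has its ether oxygens at C1 (to ring A) and C5 (to ring C), hydroxyls at C3 and C4, and CH at C2 and C6. Ring C is pentaoxygenated: C1 carries the oxygen to ring B, C5 the oxygen to ring D, C2, C4 and C6 carry hydroxyls, and C3 is the only CH; ring D is a 3,4,5-trihydroxyphenyl ether. The fragile part is the free polyphenol, whose pyrogallol-type and phloroglucinol-type rings oxidise readily in air, above all in base, so the oxygens must stay alkylated until the last step. The real difficulty is positional: fourteen oxygens must be placed without error, and the ether carbons C1 and C5 of ring C and C2 of ring A are each flanked by two further oxygens. The key step uses ring D, where the ether carbon C1 lies between two CH groups (C2, C6) and faces three contiguous oxygens (C3, C4, C5): C1 and C2 map onto the two carbons of an ynol ether on the ring C oxygen, and C3–C6 onto the four ring carbons of a 3,4-dialkoxycyclobutenone.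

## Logic of the disconnections

26 ⇒ 25. Ten O–alkyl bonds are cut (nine O–CH3, one O–CH2CH3). The free polyphenol would not survive the copper, organolithium and thermal steps, so every earlier compound is a stable aryl alkyl ether. The forward step must cleave methyl and ethyl ethers and leave the three diaryl ether bonds intact.

25 ⇒ 16 + 20. Ring D is cut at C2–C3, C1–C6 and C3–C4. The diaryl ether at the doubly flanked C5 oxygen of ring C is thereby traced back to an O–C(sp) bond, and ring D to a two-carbon and a four-carbon piece. The forward step needs one regiochemistry in the ketene–alkyne union (CH terminus of 16 to the carbonyl carbon of ketene 21), and 16 must survive heating.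

20 ⇒ 17 + 18. The four-membered ring is cut at C1–C2 and C3–C4, a ketene–alkyne [2+2] through 19. Two small purchasable pieces result. The forward step needs 19 to be trapped by 18 faster than it oligomerises.

16 ⇒ 13 ⇒ 10 + 11. The triple bond is traced to a dichloroalkene (loss of two chlorines and one hydrogen), and the O–C(vinyl) bond to the phenol 10 and 11. This turns the hindered phenol oxygen into the ynol ether without any aryl coupling. The organolithium must eliminate faster than it metalates the ring CH groups between two methoxy groups.

10 ⇒ 8. The C5–O bond of ring C is traced to a C5–CHO bond (through 9). Carrying this oxygen as a formyl group tells the two meta oxygens of ring C apart, needs no protecting group and lowers the oxidation sensitivity of the phenol used in the coupling. The forward oxidation needs aryl migration, not hydride migration.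

8 ⇒ 5 + 7. The ring B C5–O bond is cut, with the oxygen staying on ring C. The ring C carbon is too hindered to serve as the electrophile, so ring C enters as the phenol and ring B as the bromide. The forward step is the hardest etherification: a doubly flanked phenoxide with an ortho-methoxy aryl bromide.

7 ⇒ 4. The C–CHO bond is cut. The two free positions of 4 are equivalent, so no regiochemical question arises; the step must tolerate the free hydroxyl.

5 ⇒ 3 + 4. The ring B C1–O bond is cut, with the oxygen staying on ring A. The hindered partner is again the nucleophile and the ring B carbon, flanked by two CH, is the electrophile. The forward step must react at iodine and leave bromine.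

3 ⇒ 2 ⇒ 1. One O–CH3 bond and the C–I bond are cut. Iodination para to a free hydroxyl whose ortho positions are both occupied fixes the halogen pattern of ring B.

## Other disconnections considered

Alternative 1: The cut removes both ether bonds of ring B (C1–O and C5–O) and traces the ring to 2,4,6-trifluorobenzaldehyde A1. Its formyl carbon and last fluorine stand for the C4 and C3 oxygens. In the forward step the phenoxide of 4 would displace the para fluorine, and the phenoxide of the ring C–D phenol A2 would then displace an ortho fluorine, to give A3 in one pot.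
- In favour: three pieces are joined in one operation without a transition metal. The doubly flanked ring C oxygen attacks an activated fluoroarene, which is a better prospect than step 5 of the chosen plan. In convergence the alternative is the better of the two.
- Against: A1 does not dictate para-before-ortho substitution, since coordination of the counter-ion to the formyl oxygen assists ortho attack. The second substitution occurs on a ring already deactivated by a para aryloxy group. The last fluorine must later be exchanged for oxygen on a ring with two aryloxy donors, before Dakin oxidation of the aldehyde. A2 still contains the ring C–ring D ether, which would have to be made separately, most simply by copper coupling of a ring C phenol with 5-bromo-1,2,3-trimethoxybenzene A4.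
- Comparison: nucleophilic aromatic substitution is mechanistically more predictable than the ketene cascade. The step counts are about equal. The chosen plan fixes every oxygen position through its building blocks, whereas this one depends on discrimination between fluorines.

Alternative 2: The cut opens ring A at C1–C2 and unfolds it to the triketo ester A5. The forward step is a base-mediated intramolecular Claisen condensation, in which the aryloxy-bearing C6 attacks the ester carbon; enolisation then gives the triol A6.
- In favour: the ring A–O–ring B bond, whose ring A carbon is flanked by two oxygens, is made as a simple alkyl aryl ether before ring A exists. This is the same idea as the chosen key step (a ring grown on a pre-formed ether oxygen), and in concept it is its equal. No metal is needed.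
- Against: 3,5-dioxo esters tend to close through oxygen to 4-hydroxy-2-pyranones. The Claisen mode needs a carbanion at C6, the least acidic of the three methylene positions, hence polyanion conditions. A6 emerges as a free triol that must be methylated again before the copper and organolithium steps.
- Comparison: the same bond costs one favourable step in the chosen plan (step 3), so the chosen plan is better in step economy. The alternative is better only in avoiding a metal.

Alternative 3: The cut opens ring C at C3–C4 and contracts it to the cyclobutenone A7, which derives from a squarate ester and already carries the ring D aryloxy group. Thermolysis would open A7 to a dienylketene, whose 6π closure gives A8.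
- In favour: the cascade is unimolecular and well precedented. It places all five oxygens of ring C and tells them apart (free hydroxyl at C4, silyl ether at C1, methyl ether at C6, ethyl ether at C2). The ring D ether comes from addition–elimination on the squarate, not from an arene coupling. In mechanistic predictability this is the better of the two, since no bimolecular cycloaddition has to compete with ketene decomposition.
- Against: the alkenyl-lithium addition must distinguish the two carbonyls of an aryloxy/methoxy squarate. A8 then needs capping of the C4 hydroxyl, release of the C1 oxygen and copper coupling of that doubly flanked phenol with the ring B bromide. That is the same hindered etherification as step 5, now late and with ring D attached.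
- Comparison: the chosen plan gets the ring C pattern from 4 in two simple operations (steps 4 and 6), so it is shorter. The alternative is stronger in mechanism, the chosen plan in step economy.

Key step: step 10

Remark on the chemistry: following the atoms through the key step (alkyne O-carbon → ring D C1, alkyne CH → C2, carbonyl carbon of 20 → C3, C4 of 20 → C4, C3 of 20 → C5, C2 of 20 → C6) shows that 16, 20 and 25 fit the target, so no structure needed correction; the added design is the formyl group as masked ring C oxygen and the bromo-iodo ring B piece; 1, 4, 11, 17 and 18 are assumed purchasable.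

Step 1
Reactants: 1 2-bromo-6-methoxyphenol
Product: 2 2-bromo-4-iodo-6-methoxyphenol
Conditions: NIS, TsOH·H2O (cat.), MeCN, 0 °C → rt, dark
Reagents that add atoms: N-iodosuccinimide, O=C1CCC(=O)N1I
Why: Electrophilic aromatic iodination; the hydroxyl is the strongest director and both its ortho positions are occupied, so iodine should enter para to it and give the halogen pair that distinguishes the two ether positions of ring B.

Step 2
Reactants: 2 2-bromo-4-iodo-6-methoxyphenol
Product: 3 1-bromo-5-iodo-2,3-dimethoxybenzene
Conditions: MeI, K2CO3, acetone, reflux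
Reagents that add atoms: iodomethane, CI
Why: Williamson O-methylation of the phenoxide; both aryl halides are inert under these conditions.

Step 3
Reactants: 3 1-bromo-5-iodo-2,3-dimethoxybenzene; 4 2,4,6-trimethoxyphenol
Product: 5 2-(3-bromo-4,5-dimethoxyphenoxy)-1,3,5-trimethoxybenzene
Conditions: CuI (10 mol %), picolinic acid (20 mol %), K3PO4, DMSO, 80 °C, Ar
Reagents that add atoms: none
Why: Ullmann-type copper-catalysed diaryl ether synthesis; the electron-rich phenoxide of 4 is a good nucleophile despite its two ortho methoxy groups, and the unhindered C–I bond should react well below the temperature at which the ortho-substituted C–Br bond does, so the bromide is kept for step 5.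

Step 4
Reactants: 4 2,4,6-trimethoxyphenol
Product: 7 3-hydroxy-2,4,6-trimethoxybenzaldehyde, via iminium chloride 6 (not isolated)
Conditions: POCl3, DMF, 0 °C → rt; then H2O, 50 °C
Reagents that add atoms: N,N-dimethylformamide, CN(C)C=O; water, O
Why: Vilsmeier–Haack formylation; the two free ring positions of 4 are equivalent and each is ortho, ortho and para to methoxy groups, so a single aldehyde is expected; hydrolysis of 6 (and of any O-formyl group) gives 7, whose formyl group is the masked second oxygen of ring C.

Step 5
Reactants: 5 2-(3-bromo-4,5-dimethoxyphenoxy)-1,3,5-trimethoxybenzene; 7 3-hydroxy-2,4,6-trimethoxybenzaldehyde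
Product: 8 3-[2,3-dimethoxy-5-(2,4,6-trimethoxyphenoxy)phenoxy]-2,4,6-trimethoxybenzaldehyde
Conditions: CuI (20 mol %), picolinic acid (40 mol %), K3PO4, DMSO, 110 °C, Ar
Reagents that add atoms: none
Why: Ullmann-type copper-catalysed etherification with a ligand system suited to hindered partners; phenolic aldehydes are established nucleophiles in this coupling, the formyl group tempers the oxidation sensitivity of the phenoxide, and the C–Br bond of 5 is the only reactive halide.

Step 6
Reactants: 8 3-[2,3-dimethoxy-5-(2,4,6-trimethoxyphenoxy)phenoxy]-2,4,6-trimethoxybenzaldehyde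
Product: 10 3-[2,3-dimethoxy-5-(2,4,6-trimethoxyphenoxy)phenoxy]-2,4,6-trimethoxyphenol, via aryl formate 9 (not isolated)
Conditions: mCPBA, CH2Cl2, 0 °C → rt; then MeOH, Et3N (cat.), rt, Ar
Reagents that add atoms: 3-chloroperbenzoic acid, OOC(=O)c1cccc(Cl)c1
Why: Baeyer–Villiger (Dakin-type) oxidation; in the Criegee intermediate the electron-rich aryl group with two ortho methoxy groups should migrate in preference to hydrogen to give 9, which is methanolysed to the phenol; at 0 °C the aldehyde should react with the peracid faster than the methoxyarenes do.

Step 7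
Reactants: 10 3-[2,3-dimethoxy-5-(2,4,6-trimethoxyphenoxy)phenoxy]-2,4,6-trimethoxyphenol; 11 trichloroethylene
Product: 13 1-{[(E)-1,2-dichloroethenyl]oxy}-3-[2,3-dimethoxy-5-(2,4,6-trimethoxyphenoxy)phenoxy]-2,4,6-trimethoxybenzene, via dichloroacetylene 12 (not isolated)
Conditions: K2CO3, DMF, 70 °C, closed flask under Ar
Reagents that add atoms: none
Why: Known O-(1,2-dichlorovinyl)ation of phenols: base removes HCl from 11 to give 12, to which the phenoxide adds anti (hence the E-alkene); the small linear electrophile should tolerate the two ortho methoxy groups.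

Step 8
Reactants: 13 1-{[(E)-1,2-dichloroethenyl]oxy}-3-[2,3-dimethoxy-5-(2,4,6-trimethoxyphenoxy)phenoxy]-2,4,6-trimethoxybenzene
Product: 16 1-(ethynyloxy)-3-[2,3-dimethoxy-5-(2,4,6-trimethoxyphenoxy)phenoxy]-2,4,6-trimethoxybenzene, via chloroethynyl ether 14 (not isolated), via lithium acetylide 15 (not isolated)
Conditions: n-BuLi (2.3 equiv), THF, −78 → −40 °C; aq. NH4Cl, −78 °C; used without storage
Reagents that add atoms: none
Why: Known conversion of 1,2-dichlorovinyl ethers into ynol ethers: deprotonation and loss of LiCl give 14, chlorine–lithium exchange gives 15, and protonation gives 16; at −78 °C these events should be much faster than lithiation of the ring CH groups between two methoxy groups.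

Step 9
Reactants: 17 methoxyacetyl chloride; 18 ethoxyacetylene
Product: 20 3-ethoxy-4-methoxycyclobut-2-en-1-one (racemic), via methoxyketene 19 (not isolated)
Conditions: Et3N, Et2O, 0 °C → rt, slow addition of 17 to 18 (excess) and Et3N
Reagents that add atoms: none
Why: Dehydrochlorination gives ketene 19, which undergoes the known [2+2] cycloaddition of ketenes with ethoxyacetylene; the nucleophilic CH terminus of 18 bonds to the ketene carbonyl carbon, which places ethoxy at C3 and methoxy at C4; the one stereocentre (C4) forms racemic and is destroyed in step 10.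

Step 10
Reactants: 16 1-(ethynyloxy)-3-[2,3-dimethoxy-5-(2,4,6-trimethoxyphenoxy)phenoxy]-2,4,6-trimethoxybenzene; 20 3-ethoxy-4-methoxycyclobut-2-en-1-one
Product: 25 5-{3-[2,3-dimethoxy-5-(2,4,6-trimethoxyphenoxy)phenoxy]-2,4,6-trimethoxyphenoxy}-3-ethoxy-2-methoxyphenol, via vinylketene 21 (not isolated), via vinylcyclobutenone 22 (not isolated), via dienylketene 23 (not isolated), via cyclohexadienone 24 (not isolated)
Conditions: PhMe, 80–100 °C, sealed tube, Ar; 20 (1.5 equiv) added in portions
Reagents that add atoms: none
Why: On heating, 20 should undergo 4π conrotatory ring opening, with the methoxy group turning outward, to vinylketene 21. The ketene C=C of 21 then adds [2+2] to the polarised alkyne of 16: the nucleophilic CH terminus attacks the ketene carbonyl carbon and the oxygen-stabilised carbon closes onto the ketene α-carbon, giving 22. Reversible 4π opening of 22 gives dienylketene 23, whose thermal 6π disrotatory electrocyclisation (carbonyl carbon to the methoxy-bearing terminus) closes the six-membered carbocycle as 24, and enolisation gives the phenol 25. The closest known reaction is the Danheiser benzannulation of cyclobutenones with alkoxy- and silyloxyacetylenes, and 3-alkoxycyclobutenones made from ketenes and ethoxyacetylene are known to open thermally to vinylketenes. No stereocentre is created, since the sp3 carbons of 22 and 24 are erased by ring opening and by enolisation. The selectivity needed is the regiochemistry of the ketene–alkyne union; the ether oxygen on the alkyne secures it, so that the aryloxy carbon becomes ring D C1 between two CH, and the two ortho methoxy groups of ring C twist the arene out of conjugation with that oxygen, which leaves its lone pair free to activate the alkyne. Only the isomer of 23 with ketene and alkoxyvinyl groups cis across the central double bond can close; the other reverts to 22, so the sequence should funnel to 25.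

Step 11
Reactants: 25 5-{3-[2,3-dimethoxy-5-(2,4,6-trimethoxyphenoxy)phenoxy]-2,4,6-trimethoxyphenoxy}-3-ethoxy-2-methoxyphenol
Product: 26 2-{3,4-dihydroxy-5-[2,4,6-trihydroxy-3-(3,4,5-trihydroxyphenoxy)phenoxy]phenoxy}benzene-1,3,5-triol
Conditions: BBr3 (excess), CH2Cl2, −78 °C → rt; then H2O, Ar; isolation under Ar
Reagents that add atoms: none
Why: Lewis acid-mediated dealkylation of aryl alkyl ethers (coordination of boron at oxygen, bromide attack at the alkyl carbon); the nine methyl ethers and the ethyl ether should be cleaved, while the three diaryl ethers offer no alkyl carbon for attack and remain.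

## Compound list

In the names of 22–24, ArO– stands for 3-[2,3-dimethoxy-5-(2,4,6-trimethoxyphenoxy)phenoxy]-2,4,6-trimethoxyphenoxy, which is compound 10 bound through its oxygen.

1 | 2-bromo-6-methoxyphenol | COc1cccc(Br)c1O | starting material
2 | 2-bromo-4-iodo-6-methoxyphenol | COc1cc(I)cc(Br)c1O | intermediate
3 | 1-bromo-5-iodo-2,3-dimethoxybenzene | COc1cc(I)cc(Br)c1OC | intermediate
4 | 2,4,6-trimethoxyphenol | COc1cc(OC)c(O)c(OC)c1 | starting material
5 | 2-(3-bromo-4,5-dimethoxyphenoxy)-1,3,5-trimethoxybenzene | COc1cc(OC)c(Oc2cc(OC)c(OC)c(Br)c2)c(OC)c1 | intermediate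
6 | N-[(3-hydroxy-2,4,6-trimethoxyphenyl)methylidene]-N-methylmethanaminium chloride | C[N+](C)=Cc1c(OC)cc(OC)c(O)c1OC.[Cl-] | intermediate (not isolated)
7 | 3-hydroxy-2,4,6-trimethoxybenzaldehyde | O=Cc1c(OC)cc(OC)c(O)c1OC | intermediate
8 | 3-[2,3-dimethoxy-5-(2,4,6-trimethoxyphenoxy)phenoxy]-2,4,6-trimethoxybenzaldehyde | O=Cc1c(OC)cc(OC)c(Oc2cc(Oc3c(OC)cc(OC)cc3OC)cc(OC)c2OC)c1OC | intermediate
9 | 3-[2,3-dimethoxy-5-(2,4,6-trimethoxyphenoxy)phenoxy]-2,4,6-trimethoxyphenyl formate | O=COc1c(OC)cc(OC)c(Oc2cc(Oc3c(OC)cc(OC)cc3OC)cc(OC)c2OC)c1OC | intermediate (not isolated)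
10 | 3-[2,3-dimethoxy-5-(2,4,6-trimethoxyphenoxy)phenoxy]-2,4,6-trimethoxyphenol | Oc1c(OC)cc(OC)c(Oc2cc(Oc3c(OC)cc(OC)cc3OC)cc(OC)c2OC)c1OC | intermediate
11 | trichloroethylene | ClC=C(Cl)Cl | starting material
12 | dichloroacetylene | ClC#CCl | intermediate (not isolated)
13 | 1-{[(E)-1,2-dichloroethenyl]oxy}-3-[2,3-dimethoxy-5-(2,4,6-trimethoxyphenoxy)phenoxy]-2,4,6-trimethoxybenzene | Cl/C=C(/Cl)Oc1c(OC)cc(OC)c(Oc2cc(Oc3c(OC)cc(OC)cc3OC)cc(OC)c2OC)c1OC | intermediate
14 | 1-[(chloroethynyl)oxy]-3-[2,3-dimethoxy-5-(2,4,6-trimethoxyphenoxy)phenoxy]-2,4,6-trimethoxybenzene | ClC#COc1c(OC)cc(OC)c(Oc2cc(Oc3c(OC)cc(OC)cc3OC)cc(OC)c2OC)c1OC | intermediate (not isolated)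
15 | ({3-[2,3-dimethoxy-5-(2,4,6-trimethoxyphenoxy)phenoxy]-2,4,6-trimethoxyphenoxy}ethynyl)lithium | [Li]C#COc1c(OC)cc(OC)c(Oc2cc(Oc3c(OC)cc(OC)cc3OC)cc(OC)c2OC)c1OC | intermediate (not isolated)
16 | 1-(ethynyloxy)-3-[2,3-dimethoxy-5-(2,4,6-trimethoxyphenoxy)phenoxy]-2,4,6-trimethoxybenzene | C#COc1c(OC)cc(OC)c(Oc2cc(Oc3c(OC)cc(OC)cc3OC)cc(OC)c2OC)c1OC | intermediate
17 | methoxyacetyl chloride | COCC(=O)Cl | starting material
18 | ethoxyacetylene | C#COCC | starting material
19 | methoxyketene (2-methoxyethen-1-one) | COC=C=O | intermediate (not isolated)
20 | 3-ethoxy-4-methoxycyclobut-2-en-1-one (racemic) | CCOC1=CC(=O)C1OC | intermediate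
21 | (3Z)-3-ethoxy-4-methoxybuta-1,3-dien-1-one | CO/C=C(OCC)/C=C=O | intermediate (not isolated)
22 | 3-ArO-4-[(Z)-1-ethoxy-2-methoxyethenyl]cyclobut-2-en-1-one (racemic) | CO/C=C(OCC)/C1C(=O)C=C1Oc2c(OC)cc(OC)c(Oc3cc(Oc4c(OC)cc(OC)cc4OC)cc(OC)c3OC)c2OC | intermediate (not isolated)
23 | (3E,5Z)-3-ArO-5-ethoxy-6-methoxyhexa-1,3,5-trien-1-one | CO/C=C(OCC)/C=C(Oc1c(OC)cc(OC)c(Oc2cc(Oc3c(OC)cc(OC)cc3OC)cc(OC)c2OC)c1OC)\C=C=O | intermediate (not isolated)
24 | 3-ArO-5-ethoxy-6-methoxycyclohexa-2,4-dien-1-one (racemic) | O=C1C=C(Oc2c(OC)cc(OC)c(Oc3cc(Oc4c(OC)cc(OC)cc4OC)cc(OC)c3OC)c2OC)C=C(OCC)C1OC | intermediate (not isolated)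
25 | 5-{3-[2,3-dimethoxy-5-(2,4,6-trimethoxyphenoxy)phenoxy]-2,4,6-trimethoxyphenoxy}-3-ethoxy-2-methoxyphenol | CCOc1cc(Oc2c(OC)cc(OC)c(Oc3cc(Oc4c(OC)cc(OC)cc4OC)cc(OC)c3OC)c2OC)cc(O)c1OC | intermediate
26 | 2-{3,4-dihydroxy-5-[2,4,6-trihydroxy-3-(3,4,5-trihydroxyphenoxy)phenoxy]phenoxy}benzene-1,3,5-triol | Oc1cc(O)c(Oc2cc(O)c(O)c(Oc3c(O)cc(O)c(Oc4cc(O)c(O)c(O)c4)c3O)c2)c(O)c1 | target

## Step count and least certain steps

Total: 11 steps. Longest linear sequence: 9 steps (1, 2, 3, 5, 6, 7, 8, 10, 11); steps 4 and 9 are side branches.

Least certain, in this order: the key step 10, then steps 5, 8, 4 and 11.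

Key step 10. The most likely failure is slow capture of vinylketene 21 by the hindered aryloxyalkyne, which is less nucleophilic than an alkoxyalkyne. Self-condensation of the ketene and thermal oligomerisation of 16 would then outrun ring formation. O-acylation of the phenol product by surplus ketene would also lower the return, although such an ester can be methanolysed back. The fallback sets out from 10 and comes back at 26. Copper-catalysed coupling of 10 with 5-bromo-1,2,3-trimethoxybenzene A4 (CuI, picolinic acid, K3PO4, DMSO, 90 °C) pairs a hindered phenoxide with an unhindered bromide, as in step 3. It should give 1,3,5-trimethoxy-2-{3,4-dimethoxy-5-[2,4,6-trimethoxy-3-(3,4,5-trimethoxyphenoxy)phenoxy]phenoxy}benzene F1, which BBr3 converts into 26 as in step 11. This fallback is shorter than steps 7–10 but gives up the ring-growth strategy.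

For step 5, oxidative addition at the ortho-methoxy C–Br bond may be too slow for the doubly flanked phenoxide. Protodebromination of 5 and oxidative loss of the phenoxide at 110 °C would then dominate. The fallback sets out from 5 and comes back at 8. Copper-catalysed halogen exchange (CuI, NaI, trans-N,N'-dimethylcyclohexane-1,2-diamine, dioxane, 110 °C) should give 2-(3-iodo-4,5-dimethoxyphenoxy)-1,3,5-trimethoxybenzene F2. Its C–I bond can be coupled with 7 at 80–90 °C under the conditions of step 3.

For step 8, the terminal ynol ether may be lost by hydration or oligomerisation during work-up and concentration, and warming before elimination is complete would allow ring metalation. The fallback sets out from 13 and comes back at 16. Acetylide 15 is quenched with Me3SiCl to give {[3-(2,3-dimethoxy-5-(2,4,6-trimethoxyphenoxy)phenoxy)-2,4,6-trimethoxyphenoxy]ethynyl}trimethylsilane F3, which can be purified and stored. It is desilylated (K2CO3 (cat.), MeOH, 0 °C) just before step 10, and 16 is carried on as a solution.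

For step 4, the free hydroxyl may consume the formylating agent by O-formylation, and the very electron-rich phenol may degrade oxidatively during the acidic work-up. The fallback sets out from 4 and comes back at 7. Acetylation (Ac2O, pyridine) gives 2,4,6-trimethoxyphenyl acetate F4. Vilsmeier–Haack formylation then gives 3-formyl-2,4,6-trimethoxyphenyl acetate F5, and methanolysis (K2CO3 (cat.), MeOH) releases 7.

For step 11, cleavage of ten ethers may stop short when partly dealkylated boron aryloxides precipitate, and the free polyphenol may oxidise during isolation. The fallback sets out from 25 and comes back at 26. The crude product of the BBr3 reaction is acetylated at once (Ac2O, pyridine) to the undecaacetate of 26 F6, which is stable and can be chromatographed, so that incompletely cleaved material is removed. Deacetylation (NaOMe (cat.), MeOH, Ar, then acidic resin) then releases 26.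

## Further compounds

F1 | step 10 | 1,3,5-trimethoxy-2-{3,4-dimethoxy-5-[2,4,6-trimethoxy-3-(3,4,5-trimethoxyphenoxy)phenoxy]phenoxy}benzene | COc1cc(Oc2c(OC)cc(OC)c(Oc3cc(Oc4c(OC)cc(OC)cc4OC)cc(OC)c3OC)c2OC)cc(OC)c1OC
F2 | step 5 | 2-(3-iodo-4,5-dimethoxyphenoxy)-1,3,5-trimethoxybenzene | COc1cc(OC)c(Oc2cc(OC)c(OC)c(I)c2)c(OC)c1
F3 | step 8 | {[3-(2,3-dimethoxy-5-(2,4,6-trimethoxyphenoxy)phenoxy)-2,4,6-trimethoxyphenoxy]ethynyl}trimethylsilane | C[Si](C)(C)C#COc1c(OC)cc(OC)c(Oc2cc(Oc3c(OC)cc(OC)cc3OC)cc(OC)c2OC)c1OC
F4 | step 4 | 2,4,6-trimethoxyphenyl acetate | CC(=O)Oc1c(OC)cc(OC)cc1OC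
F5 | step 4 | 3-formyl-2,4,6-trimethoxyphenyl acetate | CC(=O)Oc1c(OC)cc(OC)c(C=O)c1OC
F6 | step 11 | undecaacetate of 26 | CC(=O)Oc1cc(OC(C)=O)c(Oc2cc(OC(C)=O)c(OC(C)=O)c(Oc3c(OC(C)=O)cc(OC(C)=O)c(Oc4cc(OC(C)=O)c(OC(C)=O)c(OC(C)=O)c4)c3OC(C)=O)c2)c(OC(C)=O)c1
A1 | alternative 1 | 2,4,6-trifluorobenzaldehyde | O=Cc1c(F)cc(F)cc1F
A2 | alternative 1 | 2,4,6-trimethoxy-3-(3,4,5-trimethoxyphenoxy)phenol | Oc1c(OC)cc(OC)c(Oc2cc(OC)c(OC)c(OC)c2)c1OC
A3 | alternative 1 | 2-fluoro-4-(2,4,6-trimethoxyphenoxy)-6-[2,4,6-trimethoxy-3-(3,4,5-trimethoxyphenoxy)phenoxy]benzaldehyde | O=Cc1c(F)cc(Oc2c(OC)cc(OC)cc2OC)cc1Oc1c(OC)cc(OC)c(Oc2cc(OC)c(OC)c(OC)c2)c1OC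
A4 | alternative 1 | 5-bromo-1,2,3-trimethoxybenzene | COc1cc(Br)cc(OC)c1OC
A5 | alternative 2 | methyl 6-(3-bromo-4,5-dimethoxyphenoxy)-3,5-dioxohexanoate | COC(=O)CC(=O)CC(=O)COc1cc(OC)c(OC)c(Br)c1
A6 | alternative 2 | 2-(3-bromo-4,5-dimethoxyphenoxy)benzene-1,3,5-triol | Oc1cc(O)c(Oc2cc(OC)c(OC)c(Br)c2)c(O)c1
A7 | alternative 3 | 4-(1-ethoxyethenyl)-3-methoxy-2-(3,4,5-trimethoxyphenoxy)-4-(trimethylsilyloxy)cyclobut-2-en-1-one (racemic) | CCOC(=C)C1(O[Si](C)(C)C)C(OC)=C(Oc2cc(OC)c(OC)c(OC)c2)C1=O
A8 | alternative 3 | 5-ethoxy-3-methoxy-2-(3,4,5-trimethoxyphenoxy)-4-(trimethylsilyloxy)phenol | CCOc1cc(O)c(Oc2cc(OC)c(OC)c(OC)c2)c(OC)c1O[Si](C)(C)C
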